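The oxolane is numbered O1, C2 (pentyl), C3 (ester oxygen), C4, C5, with C1' as the carbinol carbon. The ring is read as a cyclobutanone that lacks O1: C2–C3 and C4–C5 are made together in a ketene–enol ether (2+2) cycloaddition, and the extra C2–C5 bond is later cut by Baeyer–Villiger insertion of O1. The key step exploits the oxygen on C3, β to C5 and cis to the pentyl group on C2, which is the regio- and stereochemical signature of such cycloadducts. Its precursors are pentylketene, made in the flask from heptanoyl chloride, and the vinyl ether of a chiral 1-arylethanol. C5 is then set by ionic reduction and C1' by chelation-controlled Grignard addition.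

Key step: step 2

Assumption: the (S)-configured auxiliary is taken to direct the ketene to the face of the vinyl ether that gives (3S); if the induction has the opposite sense, the (R)-alcohol is used and the route is otherwise unchanged.

Step 1
Reactants: 1 (1S)-1-[2,4,6-tri(propan-2-yl)phenyl]ethanol; 2 butyl vinyl ether
Product: 3 2-[(1S)-1-(ethenyloxy)ethyl]-1,3,5-tri(propan-2-yl)benzene
Conditions: Pd(OCOCF3)2 (cat.), 4,7-diphenyl-1,10-phenanthroline (cat.), Et3N (cat.), neat 2, 75 °C
Reagents that add atoms: none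
Why: Transfer vinylation (transetherification) under divalent palladium catalysis exchanges only the O–H bond, so the carbinol stereocentre of the auxiliary is untouched.

Step 2
Reactants: 3 2-[(1S)-1-(ethenyloxy)ethyl]-1,3,5-tri(propan-2-yl)benzene; 4 heptanoyl chloride
Product: 6 (2S,3S)-2-pentyl-3-{(1S)-1-[2,4,6-tri(propan-2-yl)phenyl]ethoxy}cyclobutan-1-one, via pentylketene 5 (not isolated)
Conditions: Et3N (2.9 equiv), MeCN, 60 °C, slow addition of 4 (3 equiv) to 3
Reagents that add atoms: none
Why: Et3N dehydrochlorinates 4 to pentylketene 5, whose electrophilic carbonyl carbon (C5) is attacked by the CH2 terminus of vinyl ether 3 (C4) while the ketene α-carbon (C2) closes onto the oxygen-stabilised carbon (C3) in an asynchronous thermal (2+2) cycloaddition. The closest known reaction type is the cycloaddition of ketenes made from acyl chlorides with alkyl vinyl ethers to give 3-alkoxycyclobutanones, and that of ketenes with enol ethers of chiral 1-arylethanols. The cyclobutanone ring closes by this (2+2) mode, with C2–C3 and C4–C5 as the new bonds and C2–C5 brought in by the ketene. C3 is controlled by the auxiliary, whose triisopropylphenyl group shields one face of the vinyl ether; C2 is controlled by the ketene approach, which turns the pentyl group towards the alkoxy-bearing carbon and so should give the cis isomer under kinetic control. The step needs regioselectivity, secured by the donor oxygen on the carbon that becomes C3, and cross-cycloaddition in preference to ketene dimerization, secured by slow addition of excess 4 to 3; the medium buffered by Et3NHCl limits epimerization at C2.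

Step 3
Reactants: 6 (2S,3S)-2-pentyl-3-{(1S)-1-[2,4,6-tri(propan-2-yl)phenyl]ethoxy}cyclobutan-1-one
Product: 7 (4S,5S)-5-pentyl-4-{(1S)-1-[2,4,6-tri(propan-2-yl)phenyl]ethoxy}oxolan-2-one
Conditions: mCPBA, NaHCO3, CH2Cl2, 0 °C
Reagents that add atoms: 3-chloroperoxybenzoic acid (mCPBA), OOC(=O)c1cccc(Cl)c1
Why: Baeyer–Villiger oxidation, fast for the strained cyclobutanone, in which the more substituted α-carbon C2 migrates to oxygen with retention, so O1 enters between C2 and C5, the temporary C2–C5 bond is cut and the cis C2/C3 relationship is kept.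

Step 4
Reactants: 7 (4S,5S)-5-pentyl-4-{(1S)-1-[2,4,6-tri(propan-2-yl)phenyl]ethoxy}oxolan-2-one
Product: 8 (4S,5S)-2-ethenyl-5-pentyl-4-{(1S)-1-[2,4,6-tri(propan-2-yl)phenyl]ethoxy}oxolan-2-ol (mixture at C2 of the lactol)
Conditions: CH2=CHMgBr (1.3 equiv), THF, −78 °C; aq. NH4Cl
Reagents that add atoms: vinylmagnesium bromide, C=C[Mg]Br
Why: Grignard addition to the lactone carbonyl, where the tetrahedral magnesium alkoxide survives at −78 °C so that only one vinyl group is delivered and enolization with loss of the C3 alkoxy group is limited; the new hemiketal centre is a mixture that is erased in step 5.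

Step 5
Reactants: 8 (4S,5S)-2-ethenyl-5-pentyl-4-{(1S)-1-[2,4,6-tri(propan-2-yl)phenyl]ethoxy}oxolan-2-ol
Product: 10 (2S,3S,5R)-5-ethenyl-2-pentyloxolan-3-ol, via ethenyl oxolane ether 9 (not isolated)
Conditions: Et3SiH (6 equiv), BF3·OEt2, CH2Cl2, −78 to −40 °C; then CF3CO2H, 0 °C; NaHCO3, MeOH
Reagents that add atoms: none
Why: Ionic silane reduction of the lactol: BF3·OEt2 gives the five-membered oxocarbenium ion, whose envelope carries the C3 oxygen pseudoaxial and the cis C2 pentyl pseudoequatorial, so hydride should attack C5 from the inside face, cis to the C3 oxygen, placing the vinyl group trans to both substituents (5R); CF3CO2H then ionizes the benzylic auxiliary ether and the remaining silane reduces the cation, so the C3–O bond is not broken.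

Step 6
Reactants: 10 (2S,3S,5R)-5-ethenyl-2-pentyloxolan-3-ol; 11 hexadecanoyl chloride
Product: 12 (2S,3S,5R)-5-ethenyl-2-pentyloxolan-3-yl hexadecanoate
Conditions: pyridine, DMAP (cat.), CH2Cl2, 0 °C to rt
Reagents that add atoms: none
Why: Nucleophilic acyl substitution on the only hydroxyl group under DMAP catalysis, with the C3–O bond and all stereocentres untouched.

Step 7
Reactants: 12 (2S,3S,5R)-5-ethenyl-2-pentyloxolan-3-yl hexadecanoate
Product: 13 (2S,3S,5R)-5-formyl-2-pentyloxolan-3-yl hexadecanoate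
Conditions: O3, CH2Cl2, −78 °C; PPh3
Reagents that add atoms: ozone, [O-][O+]=O
Why: Ozonolysis of the only C=C bond with reductive work-up gives the α-alkoxy aldehyde under neutral conditions that should not epimerize C5, and the ester is inert.

Step 8
Reactants: 13 (2S,3S,5R)-5-formyl-2-pentyloxolan-3-yl hexadecanoate; 14 9-bromonon-1-ene
Product: 16 (2S,3S,5R)-5-[(1R)-1-hydroxydec-9-en-1-yl]-2-pentyloxolan-3-yl hexadecanoate, via non-8-enylmagnesium bromide 15 (not isolated)
Conditions: 14, Mg, Et2O, reflux; then 13, MgBr2·OEt2, CH2Cl2, −78 °C; aq. NH4Cl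
Reagents that add atoms: none
Why: Grignard addition under chelation control: magnesium bridges the aldehyde oxygen and ring O1, and the nucleophile enters from the side of the C5 hydrogen to give the threo (1'R) carbinol, the aldehyde reacting far faster than the ester at −78 °C.

Compound list
1 | (1S)-1-[2,4,6-tri(propan-2-yl)phenyl]ethanol | C[C@H](O)c1c(C(C)C)cc(C(C)C)cc1C(C)C | starting material
2 | butyl vinyl ether | C=COCCCC | starting material
3 | 2-[(1S)-1-(ethenyloxy)ethyl]-1,3,5-tri(propan-2-yl)benzene | C=CO[C@@H](C)c1c(C(C)C)cc(C(C)C)cc1C(C)C | intermediate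
4 | heptanoyl chloride | CCCCCCC(Cl)=O | starting material
5 | pentylketene (hept-1-en-1-one) | CCCCCC=C=O | intermediate
6 | (2S,3S)-2-pentyl-3-{(1S)-1-[2,4,6-tri(propan-2-yl)phenyl]ethoxy}cyclobutan-1-one | O=C1C[C@H](O[C@@H](C)c2c(C(C)C)cc(C(C)C)cc2C(C)C)[C@@H]1CCCCC | intermediate
7 | (4S,5S)-5-pentyl-4-{(1S)-1-[2,4,6-tri(propan-2-yl)phenyl]ethoxy}oxolan-2-one | O=C1C[C@H](O[C@@H](C)c2c(C(C)C)cc(C(C)C)cc2C(C)C)[C@H](CCCCC)O1 | intermediate
8 | (4S,5S)-2-ethenyl-5-pentyl-4-{(1S)-1-[2,4,6-tri(propan-2-yl)phenyl]ethoxy}oxolan-2-ol | C=CC1(O)C[C@H](O[C@@H](C)c2c(C(C)C)cc(C(C)C)cc2C(C)C)[C@H](CCCCC)O1 | intermediate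
9 | (2S,3S,5R)-5-ethenyl-2-pentyl-3-{(1S)-1-[2,4,6-tri(propan-2-yl)phenyl]ethoxy}oxolane | C=C[C@H]1C[C@H](O[C@@H](C)c2c(C(C)C)cc(C(C)C)cc2C(C)C)[C@H](CCCCC)O1 | intermediate
10 | (2S,3S,5R)-5-ethenyl-2-pentyloxolan-3-ol | C=C[C@H]1C[C@H](O)[C@H](CCCCC)O1 | intermediate
11 | hexadecanoyl chloride | CCCCCCCCCCCCCCCC(Cl)=O | starting material
12 | (2S,3S,5R)-5-ethenyl-2-pentyloxolan-3-yl hexadecanoate | C=C[C@H]1C[C@H](OC(=O)CCCCCCCCCCCCCCC)[C@H](CCCCC)O1 | intermediate
13 | (2S,3S,5R)-5-formyl-2-pentyloxolan-3-yl hexadecanoate | O=C[C@H]1C[C@H](OC(=O)CCCCCCCCCCCCCCC)[C@H](CCCCC)O1 | intermediate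
14 | 9-bromonon-1-ene | C=CCCCCCCCBr | starting material
15 | non-8-enylmagnesium bromide | C=CCCCCCCC[Mg]Br | intermediate
16 | (2S,3S,5R)-5-[(1R)-1-hydroxydec-9-en-1-yl]-2-pentyloxolan-3-yl hexadecanoate | C=CCCCCCCC[C@@H](O)[C@H]1C[C@H](OC(=O)CCCCCCCCCCCCCCC)[C@H](CCCCC)O1 | target

Total step count: 8
Longest linear sequence: 8 steps (steps 1 to 8; all other components are commercial)

Steps most likely to fail

Step 2. The cross-cycloaddition may be slow relative to ketene dimerization, the kinetic cis relationship may erode by base-mediated epimerization at C2, and facial discrimination by the auxiliary may be incomplete. The fallback sets out from 4 and 3 and comes back at 6. Heptanoyl chloride 4 is α-chlorinated (N-chlorosuccinimide, SOCl2, cat. HCl, 85 °C) to 2-chloroheptanoyl chloride F1. Et3N then releases chloro(pentyl)ketene F2 in the presence of 3; this more electrophilic ketene should add to the vinyl ether with the same regiochemistry to give (3S)-2-chloro-2-pentyl-3-{(1S)-1-[2,4,6-tri(propan-2-yl)phenyl]ethoxy}cyclobutan-1-one F3. Zinc in acetic acid removes chlorine, and protonation of the zinc enolate from the face away from the C3 alkoxy group should give 6.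

Step 5. Hydride may be delivered to the wrong face of the ring oxocarbenium ion, reduction may occur through the vinyl terminus, or the auxiliary may be lost before reduction and change the selectivity. The fallback sets C5 by a different element and runs from 7 to 9. Lactone 7 is reduced with i-Bu2AlH (toluene, −78 °C) to (4S,5S)-5-pentyl-4-{(1S)-1-[2,4,6-tri(propan-2-yl)phenyl]ethoxy}oxolan-2-ol F4. Wittig methylenation (Ph3P=CH2, THF) opens it to (4S,5S)-4-{(1S)-1-[2,4,6-tri(propan-2-yl)phenyl]ethoxy}dec-1-en-5-ol F5. Cobalt-catalysed aerobic oxidative cyclization of this pent-4-en-1-ol unit (Co(modp)2, that is bis(5,5-dimethyl-1-morpholin-4-ylhexane-1,2,4-trionato)cobalt with divalent cobalt, O2, cat. t-BuOOH, propan-2-ol, 55 °C) should close the ring trans-selectively to [(2R,4S,5S)-5-pentyl-4-{(1S)-1-[2,4,6-tri(propan-2-yl)phenyl]ethoxy}oxolan-2-yl]methanol F6. Dess–Martin oxidation gives (2R,4S,5S)-5-pentyl-4-{(1S)-1-[2,4,6-tri(propan-2-yl)phenyl]ethoxy}oxolane-2-carbaldehyde F7, and a second Wittig methylenation gives 9. Compound 9 is taken on to 10 by the acid stage of step 5 (CF3CO2H, Et3SiH).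

Step 8. Chelation control may be weak and give the C1' epimer, and some addition to the ester may compete. The fallback sets out from 13 and comes back at 16. Grignard reagent 15 is added without regard to selectivity to give (2S,3S,5R)-5-(1-hydroxydec-9-en-1-yl)-2-pentyloxolan-3-yl hexadecanoate F8 as both C1' epimers. Dess–Martin oxidation converges them to (2S,3S,5R)-5-(dec-9-enoyl)-2-pentyloxolan-3-yl hexadecanoate F9. Reduction with the bulky, non-chelating hydride LiBH(s-Bu)3 (THF, −78 °C) should attack anti to the ring C–O bond and give the threo alcohol 16, the ester being inert at this temperature.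

Further compounds
F1 | step 2 | 2-chloroheptanoyl chloride | CCCCCC(Cl)C(Cl)=O
F2 | step 2 | chloro(pentyl)ketene (2-chlorohept-1-en-1-one) | CCCCCC(Cl)=C=O
F3 | step 2 | (3S)-2-chloro-2-pentyl-3-{(1S)-1-[2,4,6-tri(propan-2-yl)phenyl]ethoxy}cyclobutan-1-one | O=C1C[C@H](O[C@@H](C)c2c(C(C)C)cc(C(C)C)cc2C(C)C)C1(Cl)CCCCC
F4 | step 5 | (4S,5S)-5-pentyl-4-{(1S)-1-[2,4,6-tri(propan-2-yl)phenyl]ethoxy}oxolan-2-ol | OC1C[C@H](O[C@@H](C)c2c(C(C)C)cc(C(C)C)cc2C(C)C)[C@H](CCCCC)O1
F5 | step 5 | (4S,5S)-4-{(1S)-1-[2,4,6-tri(propan-2-yl)phenyl]ethoxy}dec-1-en-5-ol | C=CC[C@H](O[C@@H](C)c1c(C(C)C)cc(C(C)C)cc1C(C)C)[C@H](CCCCC)O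
F6 | step 5 | [(2R,4S,5S)-5-pentyl-4-{(1S)-1-[2,4,6-tri(propan-2-yl)phenyl]ethoxy}oxolan-2-yl]methanol | OC[C@H]1C[C@H](O[C@@H](C)c2c(C(C)C)cc(C(C)C)cc2C(C)C)[C@H](CCCCC)O1
F7 | step 5 | (2R,4S,5S)-5-pentyl-4-{(1S)-1-[2,4,6-tri(propan-2-yl)phenyl]ethoxy}oxolane-2-carbaldehyde | O=C[C@H]1C[C@H](O[C@@H](C)c2c(C(C)C)cc(C(C)C)cc2C(C)C)[C@H](CCCCC)O1
F8 | step 8 | (2S,3S,5R)-5-(1-hydroxydec-9-en-1-yl)-2-pentyloxolan-3-yl hexadecanoate (both C1' epimers) | C=CCCCCCCCC(O)[C@H]1C[C@H](OC(=O)CCCCCCCCCCCCCCC)[C@H](CCCCC)O1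
F9 | step 8 | (2S,3S,5R)-5-(dec-9-enoyl)-2-pentyloxolan-3-yl hexadecanoate | C=CCCCCCCCC(=O)[C@H]1C[C@H](OC(=O)CCCCCCCCCCCCCCC)[C@H](CCCCC)O1
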